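The catalyst balance is an invariant of a closed flask: free catalyst, catalyst intermediates A, B and C and spent catalyst always sum to the catalyst charged, and each impurity that reacts moves one catalyst into spent catalyst.

| setting | oak | larch | ash | flask |
|---|---|---|---|---|
| substrate | 20 mM | 20 mM | 20 mM | 20 mM |
| reagent | 56 mM | 88 mM | 40 mM | 40.0 mM |
| free catalyst | 0.26 mM | 0.26 mM | 0.52 mM | 0.26 mM |
| impurity | 0.11 mM | 0.11 mM | 0.11 mM | 0.11 mM |
| remark | run made earlier | run made earlier | run made earlier |  |

| run | time / min | target / % | substrate / % |
|---|---|---|---|
| oak | 1.00 | 6.2 | 95.2 |
| oak | 2.00 | 8.2 | 90.3 |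
| oak | 5.00 | 20.3 | 79.9 |
| oak | 12.0 | 44.2 | 56.1 |
| larch | 1.50 | 7.9 | 91.7 |
| larch | 4.00 | 18.0 | 81.3 |
| larch | 8.00 | 32.6 | 66.8 |
| larch | 12.0 | 47.6 | 51.6 |
| ash | 3.00 | 27.9 | 69.3 |
| ash | 6.00 | 55.5 | 44.7 |
| ash | 10.0 | 86.0 | 14.6 |
| ash | 12.0 | 93.7 | 3.3 |

(standard deviation of a reading: 1 percentage point)

1. apparent order in reagent when 10% of the substrate are converted (percent change of the rate of making target for one percent more reagent charged)
2. apparent order in free catalyst when 10% of the substrate are converted (percent change of the rate of making target for one percent more free catalyst charged)

- the numbers in the tables scatter with a standard deviation of 1 percentage point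
- reactions considered so far: catalyst intermediate C -> free catalyst + target; catalyst intermediate A -> catalyst intermediate B; free catalyst + impurity -> spent catalyst; substrate + catalyst intermediate B <-> catalyst intermediate C; reagent + free catalyst -> catalyst intermediate A
- what is bound to the catalyst counts as converted

One thing looks contradictory. The ash run has twice the catalyst of the oak run and less reagent, yet the mean rate of making target goes from 0.737 mM min⁻¹ over the first 12.0 min of the oak run to 1.72 mM min⁻¹ over the first 10.0 min of the ash run, a reading 2.33 times higher.

The balance clears this up through the working catalyst, the charge of free catalyst less the charge of impurity: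

W = c(free catalyst) − c(impurity)
flask: 0.150 mM; oak: 0.150 mM; ash: 0.410 mM

From oak to ash, W rises 2.73 times, more than the rate, so the rate per working catalyst is lower in the ash run, with its lower reagent charge.

The reckoning here takes the rate as proportional to W, which gives the order in free catalyst for the flask:

c(free catalyst)/W = 1.73

The mean rates per working catalyst of the ash run and the larch run give a reading of the mean reagent order between their two reagent charges of 0.294.

The forecast gives 0.33 for reagent, higher than this reading, and 1.7 for free catalyst, holding that “the reagent steps are close to saturating”.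

The flask gives 0.20 and 1.6. The forecast's reagent order is 1.67 times the simulated one, while its catalyst order lies within the tolerance.

    catalyst intermediate C → free catalyst + target (k = 0.116 s⁻¹)
    catalyst intermediate A → catalyst intermediate B (k = 0.344 s⁻¹)
    free catalyst + impurity → spent catalyst (k = 3320 M⁻¹ s⁻¹)
    substrate + catalyst intermediate B ⇌ catalyst intermediate C (K = 2900 M⁻¹, k = 54.7 M⁻¹ s⁻¹)
    reagent + free catalyst → catalyst intermediate A (k = 78.4 M⁻¹ s⁻¹)

In the flask, reagent takes up free catalyst at 190 min⁻¹ with reagent as charged, 27.3 times faster than catalyst intermediate C gives target at 6.96 min⁻¹, and after 7.50 min free catalyst stands at 1.60% of the catalyst charged against 37.2% in catalyst intermediate C, the resting state of the round. The flask's rate of 0.747 mM min⁻¹ after 2.23 min is 4.98 min⁻¹ per working catalyst, while the ash run, at the same reagent charge, reads 4.54 min⁻¹ over its first 3.00 min.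

The numbers in the tables are calculated for an exercise; noise was put on by code.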